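**Plan**
- Retrosynthesis: the angelate C–O at C5, the acetate C–O at C1, the C1–O bond and the C7a–H bond are cut first; the exocyclic C4=CH2 is carried as a C4(OH)CH2SiMe3 carbinol (Peterson precursor), so that no second ketone ever competes with C2. Rings A and B are then opened together by cutting C3a–C7a, C1–C2 and C2–C3.
- Enabling feature: ring A is a five-membered ketone whose carbonyl C2 is flanked by C1 and C3 and whose remaining edge C3a–C7a is the fusion bond to six-membered ring B. Such a ring is what a [2+2+1] union of a C1≡C7a alkyne, a C3=C3a alkene and CO leaves behind, here from a 1,7-enyne.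
- Forward: the C4–C7 chain is L-threitol acetonide (L-tartaric acid). C7a/C1 are added by Wittig olefination and butenolide closure, isopropyl by cuprate addition, and the lactone carbons become the alkyne. Vinyl and CH2SiMe3 are then added at C4, rings B and A close in one cobalt step, and ring A is oxygenated and the esters installed.
- Stereochemistry: C5 and C6 from L-tartaric acid; C7 by trans addition to the butenolide; the temporary C4 centre by Felkin–Anh addition; C3a by the chair-like cyclisation; C7a by axial protonation in the Li/NH3 reduction; C1 by α-face Rubottom oxidation followed by Mitsunobu inversion.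

Key step: step 16

Remark: locants C1–C7a are those of the hydrindanone of the target (C1 CHOAc, C2 C=O, C3 CH2, C3a, C4 C=CH2, C5 CHOAng, C6 CHOH, C7 CH-i-Pr, C7a) and are used for every intermediate. β is the face of H-7a, α the face of H-3a. PMB = 4-methoxybenzyl, TES = SiEt3, TBS = Si(t-Bu)Me2, TMS = SiMe3.
Remark: the building blocks marked as starting materials in the compound list and all reagents are taken as commercially available.
Remark: it is assumed that the peracid in step 18 attacks the α-face of the enol ether; the opposite outcome converges on the same acetate (see the end).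

Step 1
Reactants: 1 (+)-2,3-O-isopropylidene-L-threitol
Product: 2 [(4S,5S)-5-(PMB-oxymethyl)-2,2-dimethyl-1,3-dioxolan-4-yl]methanol
Conditions: NaH (1 equiv), PMBCl, Bu4NI (cat.), THF/DMF, 0 °C to rt
Reagents that add atoms: 4-methoxybenzyl chloride, COc1ccc(CCl)cc1
Why: Williamson etherification of the monosodium alkoxide of the twofold-symmetric diol should give the mono-PMB ether, which tells the two ends apart (C4 end protected, C7 end free) without touching a stereocentre.

Step 2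
Reactants: 2 [(4S,5S)-5-(PMB-oxymethyl)-2,2-dimethyl-1,3-dioxolan-4-yl]methanol
Product: 3 (4R,5S)-5-(PMB-oxymethyl)-2,2-dimethyl-1,3-dioxolane-4-carbaldehyde
Conditions: Dess–Martin periodinane, pyridine, CH2Cl2, 0 °C to rt
Reagents that add atoms: none
Why: Dess–Martin oxidation under pyridine buffer turns the primary alcohol into the α-alkoxy aldehyde without epimerising the adjacent acetal carbon.

Step 3
Reactants: 3 (4R,5S)-5-(PMB-oxymethyl)-2,2-dimethyl-1,3-dioxolane-4-carbaldehyde; 4 methyl (triphenylphosphoranylidene)acetate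
Product: 5 methyl (2Z)-3-[(4S,5S)-5-(PMB-oxymethyl)-2,2-dimethyl-1,3-dioxolan-4-yl]prop-2-enoate
Conditions: MeOH, 0 °C
Reagents that add atoms: methyl (triphenylphosphoranylidene)acetate (4), COC(=O)C=P(c1ccccc1)(c1ccccc1)c1ccccc1
Why: Wittig olefination with the stabilised ylide in methanol is known to favour the (Z)-enoate with α-alkoxy aldehydes, and the Z geometry is what the next step needs; the minor E isomer cannot lactonise and is removed after step 4.

Step 4
Reactants: 5 methyl (2Z)-3-[(4S,5S)-5-(PMB-oxymethyl)-2,2-dimethyl-1,3-dioxolan-4-yl]prop-2-enoate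
Product: 6 (5S)-5-[(1S)-1-hydroxy-2-(PMB-oxy)ethyl]furan-2(5H)-one
Conditions: p-TsOH·H2O (cat.), MeOH/H2O, rt to 40 °C
Reagents that add atoms: none
Why: Acid hydrolysis of the acetonide frees both hydroxyls, and the C6 hydroxyl, held next to the ester by the Z alkene, should close the five-membered butenolide by transesterification in preference to the six-membered lactone, leaving C5–OH as the only free hydroxyl so that the two tartrate oxygens are told apart (the PMB ether is stable to catalytic acid).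

Step 5
Reactants: 6 (5S)-5-[(1S)-1-hydroxy-2-(PMB-oxy)ethyl]furan-2(5H)-one
Product: 7 (5S)-5-[(1S)-2-(PMB-oxy)-1-(TES-oxy)ethyl]furan-2(5H)-one
Conditions: TESCl, imidazole, CH2Cl2, 0 °C
Reagents that add atoms: chlorotriethylsilane, CC[Si](Cl)(CC)CC
Why: Silylation with the silyl chloride and imidazole protects C5–OH under conditions too mild to enolise the butenolide to a 2-silyloxyfuran, so C6 keeps its configuration.

Step 6
Reactants: 7 (5S)-5-[(1S)-2-(PMB-oxy)-1-(TES-oxy)ethyl]furan-2(5H)-one; 8 isopropylmagnesium chloride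
Product: 9 (4R,5S)-4-isopropyl-5-[(1S)-2-(PMB-oxy)-1-(TES-oxy)ethyl]oxolan-2-one
Conditions: CuBr·SMe2 (10 mol%), THF, −78 to −40 °C
Reagents that add atoms: isopropylmagnesium chloride (8), CC(C)[Mg]Cl
Why: Copper-catalysed conjugate addition of a Grignard reagent to a γ-substituted butenolide is known to occur anti to the substituent on the γ-carbon (C6 of the target), so the isopropyl group should enter trans to the side chain and set C7 in the trans-disubstituted lactone.

Step 7
Reactants: 9 (4R,5S)-4-isopropyl-5-[(1S)-2-(PMB-oxy)-1-(TES-oxy)ethyl]oxolan-2-one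
Product: 11 (3R,4S,5S)-4-hydroxy-3-isopropyl-N-methoxy-N-methyl-6-(PMB-oxy)-5-(TES-oxy)hexanamide, via chloro(methyl)aluminium N-methoxy-N-methylamide 10 (not isolated)
Conditions: MeNH(OMe)·HCl, AlMe3, CH2Cl2, 0 °C; then 9, 0 °C to rt
Reagents that add atoms: N,O-dimethylhydroxylamine hydrochloride, CNOC.Cl
Why: Aminolysis of the lactone by the aluminium amide (Weinreb amide formation) opens the ring at the acyl C–O bond and releases C6–OH, the amide being silylated at once in step 8 because γ-hydroxy amides relactonise.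

Step 8
Reactants: 11 (3R,4S,5S)-4-hydroxy-3-isopropyl-N-methoxy-N-methyl-6-(PMB-oxy)-5-(TES-oxy)hexanamide
Product: 12 (3R,4S,5S)-4-(TBS-oxy)-3-isopropyl-N-methoxy-N-methyl-6-(PMB-oxy)-5-(TES-oxy)hexanamide
Conditions: TBSOTf, 2,6-lutidine, CH2Cl2, −78 to 0 °C
Reagents that add atoms: tert-butyldimethylsilyl trifluoromethanesulfonate, CC(C)(C)[Si](C)(C)OS(=O)(=O)C(F)(F)F
Why: The silyl triflate with 2,6-lutidine silylates the hindered secondary C6–OH without disturbing the triethylsilyl ether, so that C5 and C6 now carry silyl groups of different lability.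

Step 9
Reactants: 12 (3R,4S,5S)-4-(TBS-oxy)-3-isopropyl-N-methoxy-N-methyl-6-(PMB-oxy)-5-(TES-oxy)hexanamide
Product: 13 (3R,4S,5S)-4-(TBS-oxy)-3-isopropyl-6-(PMB-oxy)-5-(TES-oxy)hexanal
Conditions: i-Bu2AlH, THF, −78 °C
Reagents that add atoms: none
Why: Hydride addition to the Weinreb amide stops at the chelated tetrahedral aluminium adduct, which gives the aldehyde only on aqueous work-up.

Step 10
Reactants: 13 (3R,4S,5S)-4-(TBS-oxy)-3-isopropyl-6-(PMB-oxy)-5-(TES-oxy)hexanal
Product: 15 1-({[(2S,3S,4S)-3-(TBS-oxy)-4-isopropyl-2-(TES-oxy)hex-5-yn-1-yl]oxy}methyl)-4-methoxybenzene, via (Z)-enol triflate 14 (not isolated)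
Conditions: PhNTf2, KN(SiMe3)2, THF, −78 °C; then LiN(i-Pr)2 (2.5 equiv), −78 to −20 °C
Reagents that add atoms: none
Why: O-Sulfonylation of the aldehyde enolate (generated in the presence of PhNTf2 to outrun aldol reaction) gives the (Z)-alkenyl triflate 14, from which the amide base removes the vinylic hydrogen anti to triflate in a β-elimination that leaves the terminal alkyne on the same two carbons C7a and C1, the known alkenyl sulfonate route from enolisable carbonyl compounds to alkynes; C7 lies β to the carbonyl and cannot epimerise.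

Step 11
Reactants: 15 1-({[(2S,3S,4S)-3-(TBS-oxy)-4-isopropyl-2-(TES-oxy)hex-5-yn-1-yl]oxy}methyl)-4-methoxybenzene
Product: 16 (2S,3S,4S)-3-(TBS-oxy)-4-isopropyl-2-(TES-oxy)hex-5-yn-1-ol
Conditions: DDQ, CH2Cl2/pH 7 buffer, 0 °C
Reagents that add atoms: none
Why: Oxidative cleavage of the PMB ether by DDQ (hydride abstraction and hydrolysis of the oxocarbenium ion) frees the C4 primary alcohol while the silyl ethers and the alkyne are inert under buffered conditions.

Step 12
Reactants: 16 (2S,3S,4S)-3-(TBS-oxy)-4-isopropyl-2-(TES-oxy)hex-5-yn-1-ol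
Product: 17 (2R,3S,4S)-3-(TBS-oxy)-4-isopropyl-2-(TES-oxy)hex-5-ynal
Conditions: Dess–Martin periodinane, pyridine, CH2Cl2, 0 °C to rt
Reagents that add atoms: none
Why: Buffered Dess–Martin oxidation gives the α-silyloxy aldehyde without epimerisation at C5; it is used without purification.

Step 13
Reactants: 17 (2R,3S,4S)-3-(TBS-oxy)-4-isopropyl-2-(TES-oxy)hex-5-ynal; 18 vinylmagnesium bromide
Product: 19 (3RS,4S,5S,6S)-5-(TBS-oxy)-6-isopropyl-4-(TES-oxy)oct-1-en-7-yn-3-ol (mixture of C4 epimers in target numbering)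
Conditions: THF, −78 °C
Reagents that add atoms: vinylmagnesium bromide (18), C=C[Mg]Br
Why: Grignard 1,2-addition to the aldehyde is far faster at −78 °C than deprotonation of the terminal alkyne, and the C4 epimer mixture is of no consequence because C4 is oxidised in the next step.

Step 14
Reactants: 19 (3RS,4S,5S,6S)-5-(TBS-oxy)-6-isopropyl-4-(TES-oxy)oct-1-en-7-yn-3-ol
Product: 20 (4R,5S,6S)-5-(TBS-oxy)-6-isopropyl-4-(TES-oxy)oct-1-en-7-yn-3-one
Conditions: Dess–Martin periodinane, pyridine, CH2Cl2, 0 °C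
Reagents that add atoms: none
Why: Dess–Martin oxidation of the allylic alcohol gives the vinyl ketone under non-basic conditions that avoid conjugate addition or polymerisation, and the enone is taken on at once.

Step 15
Reactants: 20 (4R,5S,6S)-5-(TBS-oxy)-6-isopropyl-4-(TES-oxy)oct-1-en-7-yn-3-one; 21 (trimethylsilyl)methylmagnesium chloride
Product: 23 (3R,4R,5S,6S)-5-(TBS-oxy)-6-isopropyl-4-(TES-oxy)-3-(TMS-methyl)oct-1-en-7-yn-3-ol, via (trimethylsilyl)methylcerium dichloride 22 (not isolated)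
Conditions: CeCl3 (anhydrous), THF, −78 °C; then 20, −78 °C
Reagents that add atoms: (trimethylsilyl)methylmagnesium chloride (21), C[Si](C)(C)C[Mg]Cl
Why: The organocerium reagent adds 1,2 to the enone without conjugate addition, enolisation or attack on the alkyne C–H, and Felkin–Anh approach anti to the C5–OSiEt3 bond should set the temporary C4 centre with the hydroxyl β; the resulting β-hydroxysilane is the Peterson precursor of the C4 methylene.

Step 16
Reactants: 23 (3R,4R,5S,6S)-5-(TBS-oxy)-6-isopropyl-4-(TES-oxy)-3-(TMS-methyl)oct-1-en-7-yn-3-ol; 24 Co2(CO)8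
Product: 26 (3aR,4R,5R,6S,7S)-6-(TBS-oxy)-4-hydroxy-7-isopropyl-5-(TES-oxy)-4-(TMS-methyl)-3,3a,4,5,6,7-hexahydro-2H-inden-2-one, via alkyne–Co2(CO)6 complex 25 (not isolated)
Conditions: Co2(CO)8 (1.1 equiv), CH2Cl2, rt; then N-methylmorpholine N-oxide (8 equiv), 0 °C to rt
Reagents that add atoms: Co2(CO)8 (24), O=C=[Co](=C=O)(=C=O)(=C=O)[Co](=C=O)(=C=O)(=C=O)=C=O
Why: Co2(CO)8 (zerovalent cobalt) binds the terminal alkyne C1≡C7a as the Co2(CO)6 complex 25; oxidation of a CO ligand to CO2 by the N-oxide frees a site on cobalt, the C3=C3a vinyl group coordinates and inserts into the Co–C7a bond (forming C3a–C7a), and CO insertion followed by reductive elimination joins C1–C2 and C2–C3. The closest known reaction type is the amine N-oxide-promoted intramolecular Pauson–Khand reaction of 1,7-enynes to bicyclo[4.3.0]nonenones. Ring B closes as a six-membered ring in the exo mode on both π systems (C7a attacks the inner alkene carbon C3a, while C3 and C1 stay outside the ring), and ring A closes in the same event by the two bonds from C1 and C3 to the inserted CO carbon C2, giving the C1=C7a cyclopentenone. The only new stereocentre, C3a, is controlled by the C4–C7 stereocentres through a chair-like arrangement of the forming ring B with isopropyl and CH2SiMe3 equatorial and the three oxygen substituents axial (C4–OH hydrogen-bonded to the syn-axial O6), which puts H-3a axial on the α-face; the other chair would have isopropyl and CH2SiMe3 axial and the two bulky vicinal silyl ethers gauche. The step needs this facial selectivity at the vinyl group and ring closure in the slower 1,7 mode, and the substrate secures them by the quaternary C4 and fully substituted tether (gem-disubstituent effect, folded rotamer) and by two unhindered π partners (terminal alkyne, monosubstituted alkene).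

Step 17
Reactants: 26 (3aR,4R,5R,6S,7S)-6-(TBS-oxy)-4-hydroxy-7-isopropyl-5-(TES-oxy)-4-(TMS-methyl)-3,3a,4,5,6,7-hexahydro-2H-inden-2-one
Product: 28 (3aR,4R,5R,6S,7S,7aR)-6-(TBS-oxy)-7-isopropyl-5-(TES-oxy)-2,4-bis(TMS-oxy)-4-(TMS-methyl)-3a,4,5,6,7,7a-hexahydro-3H-indene (C1=C2 enol ether; trans ring fusion), via dilithium enolate alkoxide 27 (not isolated)
Conditions: Li, NH3(l)/THF, −78 °C; NH3 removed; then Me3SiCl, Et3N, THF, −78 to 0 °C
Reagents that add atoms: chlorotrimethylsilane, C[Si](C)(C)Cl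
Why: Dissolving-metal reduction of the enone gives the β-carbanion at C7a, which is protonated axially on the β-face (the syn-axial C4 hydroxyl acting as internal proton donor) to set the trans ring fusion at C7a, and the regiodefined C1=C2 lithium enolate 27 is trapped on oxygen together with the C4 alkoxide (reductive silylation of an enone).

Step 18
Reactants: 28 (3aR,4R,5R,6S,7S,7aR)-6-(TBS-oxy)-7-isopropyl-5-(TES-oxy)-2,4-bis(TMS-oxy)-4-(TMS-methyl)-3a,4,5,6,7,7a-hexahydro-3H-indene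
Product: 31 (1S,3aR,4R,5R,6S,7S,7aS)-6-(TBS-oxy)-1-hydroxy-7-isopropyl-5-(TES-oxy)-4-(TMS-oxy)-4-(TMS-methyl)octahydro-2H-inden-2-one (1α-OH), via 1α,2α-epoxy silyl ether 29 (not isolated), via 1α-trimethylsilyloxy ketone 30 (not isolated)
Conditions: mCPBA, CH2Cl2, −20 °C; then citric acid (cat.), MeOH, 0 °C
Reagents that add atoms: 3-chloroperoxybenzoic acid, OOC(=O)c1cccc(Cl)c1
Why: Rubottom oxidation: the peracid should epoxidise the electron-rich enol ether from the α-face, anti to the pseudoaxial allylic H-7a and away from the axial 4β and 6β silyloxy groups, the epoxide 29 opens with silyl migration to 30, and mild acidic methanolysis cleaves only the labile α-keto silyl ether to give the 1α-alcohol.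

Step 19
Reactants: 31 (1S,3aR,4R,5R,6S,7S,7aS)-6-(TBS-oxy)-1-hydroxy-7-isopropyl-5-(TES-oxy)-4-(TMS-oxy)-4-(TMS-methyl)octahydro-2H-inden-2-one; 32 acetic acid
Product: 33 (1R,3aR,4R,5R,6S,7S,7aS)-6-(TBS-oxy)-7-isopropyl-2-oxo-5-(TES-oxy)-4-(TMS-oxy)-4-(TMS-methyl)octahydro-1H-inden-1-yl acetate (1β-OAc)
Conditions: PPh3, DIAD, THF, 0 °C to rt
Reagents that add atoms: acetic acid (32), CC(=O)O
Why: Mitsunobu esterification: the oxyphosphonium ion at C1, activated towards SN2 by the adjacent carbonyl, is displaced by acetate from the β-face with inversion, which sets C1 as in the target.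

Step 20
Reactants: 33 (1R,3aR,4R,5R,6S,7S,7aS)-6-(TBS-oxy)-7-isopropyl-2-oxo-5-(TES-oxy)-4-(TMS-oxy)-4-(TMS-methyl)octahydro-1H-inden-1-yl acetate
Product: 34 (1R,3aR,5S,6S,7S,7aR)-6-(TBS-oxy)-5-hydroxy-7-isopropyl-4-methylidene-2-oxooctahydro-1H-inden-1-yl acetate
Conditions: p-TsOH·H2O (cat.), MeOH/CH2Cl2, 0 °C to rt
Reagents that add atoms: none
Why: Acid-catalysed methanolysis removes the tertiary trimethylsilyl and the secondary triethylsilyl ether, and the freed tertiary β-hydroxysilane undergoes acid-mediated Peterson elimination (anti loss of Me3Si and OH) to the exocyclic C4 methylene with no regioisomer possible, while the hindered axial TBS ether at C6 and the acetate should survive.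

Step 21
Reactants: 34 (1R,3aR,5S,6S,7S,7aR)-6-(TBS-oxy)-5-hydroxy-7-isopropyl-4-methylidene-2-oxooctahydro-1H-inden-1-yl acetate; 35 angelic acid
Product: 37 (1R,3aR,5S,6S,7S,7aR)-1-acetoxy-6-(TBS-oxy)-7-isopropyl-4-methylidene-2-oxooctahydro-1H-inden-5-yl (2Z)-2-methylbut-2-enoate, via angelic 2,4,6-trichlorobenzoic anhydride 36 (not isolated)
Conditions: 2,4,6-trichlorobenzoyl chloride, Et3N, toluene, rt; then 34, toluene, 80 °C
Reagents that add atoms: angelic acid (35), C/C=C(/C)C(=O)O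
Why: Yamaguchi-type acylation through the mixed anhydride 36, run without DMAP so that no conjugate addition can isomerise the Z alkene to the tiglate, esterifies the axial allylic C5–OH, the only free hydroxyl.

Step 22
Reactants: 37 (1R,3aR,5S,6S,7S,7aR)-1-acetoxy-6-(TBS-oxy)-7-isopropyl-4-methylidene-2-oxooctahydro-1H-inden-5-yl (2Z)-2-methylbut-2-enoate
Product: 38 (1R,3aR,5S,6S,7S,7aR)-1-acetoxy-6-hydroxy-7-isopropyl-4-methylidene-2-oxooctahydro-1H-inden-5-yl (2Z)-2-methylbut-2-enoate (CNP0317011.1)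
Conditions: HF·pyridine, pyridine, THF, 0 °C to rt
Reagents that add atoms: none
Why: Fluoride cleavage of the TBS ether under weakly acidic, non-basic conditions leaves the angelate geometry, the acetate, the ketone and the exocyclic alkene untouched, and the trans-diaxial placement of O5 and O6 prevents acyl migration.

**Compound list**
1 | (+)-2,3-O-isopropylidene-L-threitol, [(4S,5S)-2,2-dimethyl-1,3-dioxolane-4,5-diyl]dimethanol | OC[C@@H]1OC(C)(C)O[C@H]1CO | starting material
2 | [(4S,5S)-5-(PMB-oxymethyl)-2,2-dimethyl-1,3-dioxolan-4-yl]methanol | COc1ccc(COC[C@@H]2OC(C)(C)O[C@H]2CO)cc1 | intermediate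
3 | (4R,5S)-5-(PMB-oxymethyl)-2,2-dimethyl-1,3-dioxolane-4-carbaldehyde | COc1ccc(COC[C@@H]2OC(C)(C)O[C@H]2C=O)cc1 | intermediate
4 | methyl (triphenylphosphoranylidene)acetate | COC(=O)C=P(c1ccccc1)(c1ccccc1)c1ccccc1 | starting material
5 | methyl (2Z)-3-[(4S,5S)-5-(PMB-oxymethyl)-2,2-dimethyl-1,3-dioxolan-4-yl]prop-2-enoate | COc1ccc(COC[C@@H]2OC(C)(C)O[C@H]2/C=C\C(=O)OC)cc1 | intermediate
6 | (5S)-5-[(1S)-1-hydroxy-2-(PMB-oxy)ethyl]furan-2(5H)-one | COc1ccc(COC[C@H](O)[C@H]2OC(=O)C=C2)cc1 | intermediate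
7 | (5S)-5-[(1S)-2-(PMB-oxy)-1-(TES-oxy)ethyl]furan-2(5H)-one | COc1ccc(COC[C@H](O[Si](CC)(CC)CC)[C@H]2OC(=O)C=C2)cc1 | intermediate
8 | isopropylmagnesium chloride | CC(C)[Mg]Cl | starting material
9 | (4R,5S)-4-isopropyl-5-[(1S)-2-(PMB-oxy)-1-(TES-oxy)ethyl]oxolan-2-one (trans) | COc1ccc(COC[C@H](O[Si](CC)(CC)CC)[C@H]2OC(=O)C[C@@H]2C(C)C)cc1 | intermediate
10 | chloro(methyl)aluminium N-methoxy-N-methylamide | C[Al](Cl)N(C)OC | intermediate
11 | (3R,4S,5S)-4-hydroxy-3-isopropyl-N-methoxy-N-methyl-6-(PMB-oxy)-5-(TES-oxy)hexanamide | COc1ccc(COC[C@H](O[Si](CC)(CC)CC)[C@@H](O)[C@@H](C(C)C)CC(=O)N(C)OC)cc1 | intermediate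
12 | (3R,4S,5S)-4-(TBS-oxy)-3-isopropyl-N-methoxy-N-methyl-6-(PMB-oxy)-5-(TES-oxy)hexanamide | COc1ccc(COC[C@H](O[Si](CC)(CC)CC)[C@@H](O[Si](C)(C)C(C)(C)C)[C@@H](C(C)C)CC(=O)N(C)OC)cc1 | intermediate
13 | (3R,4S,5S)-4-(TBS-oxy)-3-isopropyl-6-(PMB-oxy)-5-(TES-oxy)hexanal | COc1ccc(COC[C@H](O[Si](CC)(CC)CC)[C@@H](O[Si](C)(C)C(C)(C)C)[C@@H](C(C)C)CC=O)cc1 | intermediate
14 | (1Z,3S,4S,5S)-4-(TBS-oxy)-3-isopropyl-6-(PMB-oxy)-5-(TES-oxy)hex-1-en-1-yl trifluoromethanesulfonate | COc1ccc(COC[C@H](O[Si](CC)(CC)CC)[C@@H](O[Si](C)(C)C(C)(C)C)[C@@H](C(C)C)/C=C\OS(=O)(=O)C(F)(F)F)cc1 | intermediate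
15 | 1-({[(2S,3S,4S)-3-(TBS-oxy)-4-isopropyl-2-(TES-oxy)hex-5-yn-1-yl]oxy}methyl)-4-methoxybenzene | COc1ccc(COC[C@H](O[Si](CC)(CC)CC)[C@@H](O[Si](C)(C)C(C)(C)C)[C@@H](C(C)C)C#C)cc1 | intermediate
16 | (2S,3S,4S)-3-(TBS-oxy)-4-isopropyl-2-(TES-oxy)hex-5-yn-1-ol | OC[C@H](O[Si](CC)(CC)CC)[C@@H](O[Si](C)(C)C(C)(C)C)[C@@H](C(C)C)C#C | intermediate
17 | (2R,3S,4S)-3-(TBS-oxy)-4-isopropyl-2-(TES-oxy)hex-5-ynal | O=C[C@H](O[Si](CC)(CC)CC)[C@@H](O[Si](C)(C)C(C)(C)C)[C@@H](C(C)C)C#C | intermediate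
18 | vinylmagnesium bromide | C=C[Mg]Br | starting material
19 | (3RS,4S,5S,6S)-5-(TBS-oxy)-6-isopropyl-4-(TES-oxy)oct-1-en-7-yn-3-ol (epimers at the carbinol carbon) | C=CC(O)[C@H](O[Si](CC)(CC)CC)[C@@H](O[Si](C)(C)C(C)(C)C)[C@@H](C(C)C)C#C | intermediate
20 | (4R,5S,6S)-5-(TBS-oxy)-6-isopropyl-4-(TES-oxy)oct-1-en-7-yn-3-one | C=CC(=O)[C@H](O[Si](CC)(CC)CC)[C@@H](O[Si](C)(C)C(C)(C)C)[C@@H](C(C)C)C#C | intermediate
21 | (trimethylsilyl)methylmagnesium chloride | C[Si](C)(C)C[Mg]Cl | starting material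
22 | (trimethylsilyl)methylcerium dichloride | C[Si](C)(C)C[Ce](Cl)Cl | intermediate
23 | (3R,4R,5S,6S)-5-(TBS-oxy)-6-isopropyl-4-(TES-oxy)-3-(TMS-methyl)oct-1-en-7-yn-3-ol | C=C[C@](O)(C[Si](C)(C)C)[C@H](O[Si](CC)(CC)CC)[C@@H](O[Si](C)(C)C(C)(C)C)[C@@H](C(C)C)C#C | intermediate
24 | Co2(CO)8, dicobalt octacarbonyl | O=C=[Co](=C=O)(=C=O)(=C=O)[Co](=C=O)(=C=O)(=C=O)=C=O | starting material
25 | Co2(CO)6 complex of the C1≡C7a alkyne of 23 | C=C[C@](O)(C[Si](C)(C)C)[C@H](O[Si](CC)(CC)CC)[C@@H](O[Si](C)(C)C(C)(C)C)[C@@H](C(C)C)C12[CH]3[Co]1(=C=O)(=C=O)(=C=O)[Co]23(=C=O)(=C=O)=C=O | intermediate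
26 | (3aR,4R,5R,6S,7S)-6-(TBS-oxy)-4-hydroxy-7-isopropyl-5-(TES-oxy)-4-(TMS-methyl)-3,3a,4,5,6,7-hexahydro-2H-inden-2-one | O[C@]1(C[Si](C)(C)C)[C@@H]2CC(=O)C=C2[C@H](C(C)C)[C@H](O[Si](C)(C)C(C)(C)C)[C@H]1O[Si](CC)(CC)CC | intermediate
27 | dilithium salt of the 7aβ-H C1=C2 enolate of 26 (C2–OLi and C4–OLi) | [Li+].[Li+].[O-][C@]1(C[Si](C)(C)C)[C@@H]2CC([O-])=C[C@H]2[C@H](C(C)C)[C@H](O[Si](C)(C)C(C)(C)C)[C@H]1O[Si](CC)(CC)CC | intermediate
28 | (3aR,4R,5R,6S,7S,7aR)-6-(TBS-oxy)-7-isopropyl-5-(TES-oxy)-2,4-bis(TMS-oxy)-4-(TMS-methyl)-3a,4,5,6,7,7a-hexahydro-3H-indene (C1=C2 enol ether, trans-fused) | C[Si](C)(C)O[C@]1(C[Si](C)(C)C)[C@@H]2CC(O[Si](C)(C)C)=C[C@H]2[C@H](C(C)C)[C@H](O[Si](C)(C)C(C)(C)C)[C@H]1O[Si](CC)(CC)CC | intermediate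
29 | 1α,2α-epoxide of 28 | C[Si](C)(C)O[C@]1(C[Si](C)(C)C)[C@@H]2C[C@@]3(O[Si](C)(C)C)O[C@H]3[C@H]2[C@H](C(C)C)[C@H](O[Si](C)(C)C(C)(C)C)[C@H]1O[Si](CC)(CC)CC | intermediate
30 | (1S,3aR,4R,5R,6S,7S,7aS)-6-(TBS-oxy)-7-isopropyl-5-(TES-oxy)-1,4-bis(TMS-oxy)-4-(TMS-methyl)octahydro-2H-inden-2-one | C[Si](C)(C)O[C@]1(C[Si](C)(C)C)[C@@H]2CC(=O)[C@@H](O[Si](C)(C)C)[C@H]2[C@H](C(C)C)[C@H](O[Si](C)(C)C(C)(C)C)[C@H]1O[Si](CC)(CC)CC | intermediate
31 | (1S,3aR,4R,5R,6S,7S,7aS)-6-(TBS-oxy)-1-hydroxy-7-isopropyl-5-(TES-oxy)-4-(TMS-oxy)-4-(TMS-methyl)octahydro-2H-inden-2-one (1α-OH) | C[Si](C)(C)O[C@]1(C[Si](C)(C)C)[C@@H]2CC(=O)[C@@H](O)[C@H]2[C@H](C(C)C)[C@H](O[Si](C)(C)C(C)(C)C)[C@H]1O[Si](CC)(CC)CC | intermediate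
32 | acetic acid | CC(=O)O | starting material
33 | (1R,3aR,4R,5R,6S,7S,7aS)-6-(TBS-oxy)-7-isopropyl-2-oxo-5-(TES-oxy)-4-(TMS-oxy)-4-(TMS-methyl)octahydro-1H-inden-1-yl acetate (1β-OAc) | C[Si](C)(C)O[C@]1(C[Si](C)(C)C)[C@@H]2CC(=O)[C@H](OC(C)=O)[C@H]2[C@H](C(C)C)[C@H](O[Si](C)(C)C(C)(C)C)[C@H]1O[Si](CC)(CC)CC | intermediate
34 | (1R,3aR,5S,6S,7S,7aR)-6-(TBS-oxy)-5-hydroxy-7-isopropyl-4-methylidene-2-oxooctahydro-1H-inden-1-yl acetate | C=C1[C@@H]2CC(=O)[C@H](OC(C)=O)[C@H]2[C@H](C(C)C)[C@H](O[Si](C)(C)C(C)(C)C)[C@H]1O | intermediate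
35 | angelic acid, (2Z)-2-methylbut-2-enoic acid | C/C=C(/C)C(=O)O | starting material
36 | angelic 2,4,6-trichlorobenzoic anhydride | C/C=C(/C)C(=O)OC(=O)c1c(Cl)cc(Cl)cc1Cl | intermediate
37 | (1R,3aR,5S,6S,7S,7aR)-1-acetoxy-6-(TBS-oxy)-7-isopropyl-4-methylidene-2-oxooctahydro-1H-inden-5-yl (2Z)-2-methylbut-2-enoate | C=C1[C@@H]2CC(=O)[C@H](OC(C)=O)[C@H]2[C@H](C(C)C)[C@H](O[Si](C)(C)C(C)(C)C)[C@H]1OC(=O)/C(C)=C\C | intermediate
38 | (1R,3aR,5S,6S,7S,7aR)-1-acetoxy-6-hydroxy-7-isopropyl-4-methylidene-2-oxooctahydro-1H-inden-5-yl (2Z)-2-methylbut-2-enoate (CNP0317011.1) | C=C1[C@@H]2CC(=O)[C@H](OC(C)=O)[C@H]2[C@H](C(C)C)[C@H](O)[C@H]1OC(=O)/C(C)=C\C | target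

**Step count and risks**
Total step count: 22. Longest linear sequence: 22 steps (1 to 38); the route is fully linear.

Steps most likely to fail:

1. The cobalt cyclisation (step 16). The 1,7-enyne may cyclise slowly, and the free tertiary allylic β-silyl carbinol may bind cobalt or ionise with loss of the hydroxyl (Peterson-type drift to a 1,3-diene), which would stall alkene insertion. The fallback sets out from 23 and takes the hydroxyl out of play before the metal is introduced. N-(Trimethylsilyl)imidazole converts 23 into the 4-O-trimethylsilyl enyne F1. The same Co2(CO)8/N-oxide cyclisation then gives the 4-O-trimethylsilyl enone F2, in which the three axial silyloxy groups keep the same chair. Li/NH3 reduction of F2 with one equivalent of t-BuOH and Me3SiCl/Et3N trapping returns to the route at 28, where this silyl ether is present in any case.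

2. The Rubottom oxidation (step 18). The facial preference of the peracid on the enol ether rests on torsional and steric arguments, so attack may occur from the β-face or without clear preference. The fallback sets out from 28: β-face oxidation gives the 1β-hydroxy ketone F3, which already has the C1 configuration of the target. It is therefore not inverted but acetylated with retention (Ac2O, pyridine, DMAP cat., CH2Cl2, 0 °C) and returns to the route at 33. Both facial outcomes thus converge, the 1α-alcohol through the Mitsunobu step and F3 through plain acetylation.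

3. The aldehyde-to-alkyne conversion (step 10). Enolate triflation may be overrun by self-aldol condensation of the aldehyde, or the elimination may stop at the alkenyl triflate. The fallback sets out from 13 and builds the alkyne by one-carbon degradation and rehomologation. Soft enolisation (Me3SiOTf, Et3N, CH2Cl2) gives the trimethylsilyl enol ether F4. Ozonolysis with Me2S work-up cuts it to the α-branched aldehyde F5, with C7a as the formyl carbon. Seyferth–Gilbert homologation with dimethyl (1-diazo-2-oxopropyl)phosphonate and K2CO3 in MeOH at 0 °C (Ohira–Bestmann conditions, mild enough to keep C7) returns to the route at 15.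

**Further compounds**
F1 | step 16 | (3R,4R,5S,6S)-5-(TBS-oxy)-6-isopropyl-4-(TES-oxy)-3-(TMS-oxy)-3-(TMS-methyl)oct-1-en-7-yne | C=C[C@](O[Si](C)(C)C)(C[Si](C)(C)C)[C@H](O[Si](CC)(CC)CC)[C@@H](O[Si](C)(C)C(C)(C)C)[C@@H](C(C)C)C#C
F2 | step 16 | (3aR,4R,5R,6S,7S)-6-(TBS-oxy)-7-isopropyl-5-(TES-oxy)-4-(TMS-oxy)-4-(TMS-methyl)-3,3a,4,5,6,7-hexahydro-2H-inden-2-one | C[Si](C)(C)O[C@]1(C[Si](C)(C)C)[C@@H]2CC(=O)C=C2[C@H](C(C)C)[C@H](O[Si](C)(C)C(C)(C)C)[C@H]1O[Si](CC)(CC)CC
F3 | step 18 | (1R,3aR,4R,5R,6S,7S,7aS)-6-(TBS-oxy)-1-hydroxy-7-isopropyl-5-(TES-oxy)-4-(TMS-oxy)-4-(TMS-methyl)octahydro-2H-inden-2-one (1β-OH) | C[Si](C)(C)O[C@]1(C[Si](C)(C)C)[C@@H]2CC(=O)[C@H](O)[C@H]2[C@H](C(C)C)[C@H](O[Si](C)(C)C(C)(C)C)[C@H]1O[Si](CC)(CC)CC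
F4 | step 10 | (3S,4S,5S)-4-(TBS-oxy)-3-isopropyl-6-(PMB-oxy)-5-(TES-oxy)-1-(TMS-oxy)hex-1-ene (E/Z mixture) | COc1ccc(COC[C@H](O[Si](CC)(CC)CC)[C@@H](O[Si](C)(C)C(C)(C)C)[C@@H](C(C)C)C=CO[Si](C)(C)C)cc1
F5 | step 10 | (2R,3S,4S)-3-(TBS-oxy)-2-isopropyl-5-(PMB-oxy)-4-(TES-oxy)pentanal | COc1ccc(COC[C@H](O[Si](CC)(CC)CC)[C@@H](O[Si](C)(C)C(C)(C)C)[C@@H](C(C)C)C=O)cc1
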